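A direct plan would cyclize (2E,6E,10E)-geranylgeraniol A1 with a squalene–hopene cyclase. Protonation of the terminal olefin would close ring A and then ring B (C4–C5, C9–C10), water would capture the C8 cation to give labd-13E-ene-8α,15-diol A2, and the primary hydroxyl would then be acetylated. Its weakest steps would be:
- the water-terminated bicyclization, because no enzyme variant is known that would stop a C20 substrate at the bicyclic cation and hydrate it in preference to proton loss, ether formation or further ring closure;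
- the same step in turnover, because a poorly soluble allylic alcohol of non-native length would be accepted slowly, which would limit scale;
- the separate acetylation, which would add length without adding complexity.

The route rests on the C8–C9 bond: the trans-vicinal C8 tertiary carbinol and C9 branch of ring B are the retron of a ketyl–olefin closure. Ring A, with C5 set, comes from (S)-α-ionone, and a radical alkenylation builds the quaternary C10. The key step then unites two electrophilic carbons, the C8 carbonyl carbon and the β-carbon (C9) of a vinyl sulfone, in a samarium ketyl 6-exo cyclization that closes ring B last and sets C8 and C9 together. The sulfone then joins the preformed E-acetoxyprenyl unit at C11–C12 and is removed. No cation has to be stopped by water at the bicyclic stage, no enzyme is needed, and the acetate arrives with the side chain.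

Key step: step 4

Assumption: (S)-(−)-α-ionone of high enantiomeric purity is taken as a purchasable starting material; its stereocentre becomes C5 of the target. Labdane numbering is used for all atoms.

Step 1
Reactants: 1 (S)-α-ionone
Product: 3 (S)-dihydro-α-ionone, via triethylsilyl enol ether 2 (not isolated)
Conditions: Et3SiH (1.2 equiv), RhCl(PPh3)3 (1 mol%), benzene, 50 °C; then K2CO3, MeOH–H2O, rt
Reagents that add atoms: none
Why: Rhodium-catalysed 1,4-hydrosilylation of the enone (conjugate reduction) and hydrolysis of the silyl enol ether should saturate C6–C7 only, since the unactivated trisubstituted ring olefin does not react and the neutral conditions leave C5 untouched.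

Step 2
Reactants: 3 (S)-dihydro-α-ionone
Product: 4 2-methyl-2-{2-[(1S)-2,6,6-trimethylcyclohex-2-en-1-yl]ethyl}-1,3-dioxolane
Conditions: Me3SiOCH2CH2OSiMe3 (1.5 equiv), Me3SiOTf (2 mol%), CH2Cl2, −78 °C
Reagents that add atoms: 1,2-bis(trimethylsilyloxy)ethane, C[Si](C)(C)OCCO[Si](C)(C)C
Why: Noyori ketalization is aprotic and cold, so the ring olefin should not migrate to the tetrasubstituted position (which would erase C5), and the ketal keeps the carbonyl group from capturing the C10 radical of the next step.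

Step 3
Reactants: 4 2-methyl-2-{2-[(1S)-2,6,6-trimethylcyclohex-2-en-1-yl]ethyl}-1,3-dioxolane; 5 (E)-1,2-bis(phenylsulfonyl)ethene
Product: 8 4-[(1S,2S)-2,6,6-trimethyl-2-[(E)-2-(phenylsulfonyl)ethenyl]cyclohexyl]butan-2-one, via tertiary C10 radical 6 (not isolated), via ketal vinyl sulfone 7 (not isolated)
Conditions: 5 (2.5 equiv), Fe(acac)3 (0.5 equiv), PhSiH3 (3 equiv), EtOH–THF, 60 °C; then 1 M HCl, THF, rt
Reagents that add atoms: water, O
Why: Markovnikov hydrogen-atom transfer from the iron hydride formed from Fe(acac)3 and PhSiH3 (Mukaiyama-type radical hydrofunctionalization) should give the tertiary C10 radical, which adds to the bis-sulfone and expels a sulfonyl radical (Giese-type addition–β-elimination, radical alkenylation); the acceptor should enter anti to the vicinal C5 side chain and so set the quaternary C10 (S) trans to it, and the acidic work-up unmasks the ketone.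

Step 4
Reactants: 8 4-[(1S,2S)-2,6,6-trimethyl-2-[(E)-2-(phenylsulfonyl)ethenyl]cyclohexyl]butan-2-one
Product: 10 (1R,2R,4aS,8aS)-2,5,5,8a-tetramethyl-1-[(phenylsulfonyl)methyl]decahydronaphthalen-2-ol, via samarium ketyl 9 (not isolated)
Conditions: SmI2 (2.2 equiv), HMPA (6 equiv), t-BuOH (2 equiv), THF, −78 °C
Reagents that add atoms: none
Why: Electron transfer from SmI2 to the methyl ketone should give the samarium ketyl, a nucleophilic radical at the normally electrophilic C8, which adds 6-exo-trig to the β-carbon (C9) of the vinyl sulfone; the α-sulfonyl radical at C11 is then reduced by a second equivalent and protonated by t-BuOH. The closest known reaction type is the samarium diiodide ketyl–olefin cyclization onto electron-poor olefins (acrylates, unsaturated nitriles and sulfones) that gives 2-substituted cyclohexanols. Ring B closes through a chair transition state on the diequatorial conformer of 8, in which the trans C5 and C10 arms fix the trans ring fusion. At C8 the bulky, solvated O–Sm group should take the equatorial (α) position and leave the small methyl axial, syn to the C10 methyl, which gives 8R. At C9 the sulfonylvinyl arm should stay equatorial, so C11 ends β and trans to the oxygen, as is general for these cyclizations, which gives 9R. The step needs 6-exo over 7-endo closure, secured by the polarity of the acceptor, and C–C bond formation over simple carbonyl reduction, helped by the activated olefin and the low temperature.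

Step 5
Reactants: 11 3-methylbut-2-en-1-yl acetate (prenyl acetate)
Product: 12 (2E)-4-hydroxy-3-methylbut-2-en-1-yl acetate
Conditions: SeO2 (0.2 equiv), t-BuOOH (2 equiv), salicylic acid (0.1 equiv), CH2Cl2, rt
Reagents that add atoms: tert-butyl hydroperoxide, CC(C)(C)OO
Why: Riley-type allylic oxidation with catalytic SeO2 (ene reaction, then 2,3-sigmatropic shift) is known to hydroxylate the E methyl group of trisubstituted olefins, which fixes the later C13–C14 geometry as E.

Step 6
Reactants: 12 (2E)-4-hydroxy-3-methylbut-2-en-1-yl acetate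
Product: 13 (2E)-4-bromo-3-methylbut-2-en-1-yl acetate
Conditions: CBr4 (1.2 equiv), PPh3 (1.25 equiv), CH2Cl2, 0 °C
Reagents that add atoms: carbon tetrabromide, BrC(Br)(Br)Br
Why: Appel bromination displaces the oxyphosphonium ion of the primary allylic alcohol by SN2 attack under neutral conditions, so the acetate and the olefin geometry should be kept.

Step 7
Reactants: 10 (1R,2R,4aS,8aS)-2,5,5,8a-tetramethyl-1-[(phenylsulfonyl)methyl]decahydronaphthalen-2-ol; 13 (2E)-4-bromo-3-methylbut-2-en-1-yl acetate
Product: 15 (2E)-5-[(1R,2R,4aS,8aS)-2-hydroxy-2,5,5,8a-tetramethyldecahydronaphthalen-1-yl]-3-methyl-5-(phenylsulfonyl)pent-2-en-1-yl acetate (both C11 epimers), via C11,O-dilithio sulfone 14 (not isolated)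
Conditions: n-BuLi (2.1 equiv), THF, −78 to −30 °C; then 13 (1.2 equiv), −78 °C; aqueous work-up
Reagents that add atoms: none
Why: Julia-type alkylation of the sulfone-stabilized C11 carbanion with the primary allylic bromide by SN2 displacement is the coupling used for terpenoid chains and at −78 °C should outrun attack on the acetate; the new C11 centre forms as a mixture that is of no consequence.

Step 8
Reactants: 15 (2E)-5-[(1R,2R,4aS,8aS)-2-hydroxy-2,5,5,8a-tetramethyldecahydronaphthalen-1-yl]-3-methyl-5-(phenylsulfonyl)pent-2-en-1-yl acetate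
Product: 16 8α-hydroxylabd-13E-en-15-yl acetate (target)
Conditions: SmI2 (6 equiv), HMPA (12 equiv), MeOH (4 equiv), THF, −20 °C
Reagents that add atoms: none
Why: Reductive desulfonylation by electron transfer from SmI2–HMPA should cleave the C11–S bond to sulfinate and a C11 radical that is reduced and protonated, while the acetate, the isolated trisubstituted olefin and the tertiary alcohol are not reduced and no stereocentre is touched.

Compound list

1 | (S)-α-ionone, (3E)-4-[(1S)-2,6,6-trimethylcyclohex-2-en-1-yl]but-3-en-2-one | CC(=O)/C=C/[C@@H]1C(C)=CCCC1(C)C | starting material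
2 | triethylsilyl enol ether of 3, triethyl({4-[(1S)-2,6,6-trimethylcyclohex-2-en-1-yl]but-2-en-2-yl}oxy)silane | CC(O[Si](CC)(CC)CC)=CC[C@@H]1C(C)=CCCC1(C)C | intermediate
3 | (S)-dihydro-α-ionone, 4-[(1S)-2,6,6-trimethylcyclohex-2-en-1-yl]butan-2-one | CC(=O)CC[C@@H]1C(C)=CCCC1(C)C | intermediate
4 | 2-methyl-2-{2-[(1S)-2,6,6-trimethylcyclohex-2-en-1-yl]ethyl}-1,3-dioxolane | CC1(CC[C@@H]2C(C)=CCCC2(C)C)OCCO1 | intermediate
5 | (E)-1,2-bis(phenylsulfonyl)ethene | O=S(=O)(/C=C/S(=O)(=O)c1ccccc1)c1ccccc1 | starting material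
6 | tertiary C10 radical of 4 (C5 unchanged) | CC1(CC[C@@H]2[C](C)CCCC2(C)C)OCCO1 | intermediate
7 | ketal vinyl sulfone, 2-methyl-2-{2-[(1S,2S)-2,6,6-trimethyl-2-[(E)-2-(phenylsulfonyl)ethenyl]cyclohexyl]ethyl}-1,3-dioxolane | CC1(CC[C@H]2C(C)(C)CCC[C@]2(C)/C=C/S(=O)(=O)c3ccccc3)OCCO1 | intermediate
8 | 4-[(1S,2S)-2,6,6-trimethyl-2-[(E)-2-(phenylsulfonyl)ethenyl]cyclohexyl]butan-2-one | CC(=O)CC[C@H]1C(C)(C)CCC[C@]1(C)/C=C/S(=O)(=O)c2ccccc2 | intermediate
9 | samarium ketyl of 8 (C8 radical, oxygen bound to samarium; drawn as the ketyl radical anion) | C[C]([O-])CC[C@H]1C(C)(C)CCC[C@]1(C)/C=C/S(=O)(=O)c2ccccc2 | intermediate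
10 | (1R,2R,4aS,8aS)-2,5,5,8a-tetramethyl-1-[(phenylsulfonyl)methyl]decahydronaphthalen-2-ol (8α-hydroxy-11-(phenylsulfonyl)drimane) | O=S(=O)(C[C@@H]1[C@@]2(C)CCCC(C)(C)[C@@H]2CC[C@@]1(C)O)c3ccccc3 | intermediate
11 | 3-methylbut-2-en-1-yl acetate (prenyl acetate) | CC(C)=CCOC(C)=O | starting material
12 | (2E)-4-hydroxy-3-methylbut-2-en-1-yl acetate | CC(=O)OC/C=C(\C)CO | intermediate
13 | (2E)-4-bromo-3-methylbut-2-en-1-yl acetate | CC(=O)OC/C=C(\C)CBr | intermediate
14 | C11,O-dilithio derivative of 10 | [Li]C([C@@H]1[C@@]2(C)CCCC(C)(C)[C@@H]2CC[C@@]1(C)O[Li])S(=O)(=O)c3ccccc3 | intermediate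
15 | (2E)-5-[(1R,2R,4aS,8aS)-2-hydroxy-2,5,5,8a-tetramethyldecahydronaphthalen-1-yl]-3-methyl-5-(phenylsulfonyl)pent-2-en-1-yl acetate (both C11 epimers) | CC(=O)OC/C=C(\C)CC([C@@H]1[C@@]2(C)CCCC(C)(C)[C@@H]2CC[C@@]1(C)O)S(=O)(=O)c3ccccc3 | intermediate
16 | 8α-hydroxylabd-13E-en-15-yl acetate, (2E)-5-[(1R,2R,4aS,8aS)-2-hydroxy-2,5,5,8a-tetramethyldecahydronaphthalen-1-yl]-3-methylpent-2-en-1-yl acetate (CNP0268033.1) | CC(=O)OC/C=C(\C)CC[C@@H]1[C@@]2(C)CCCC(C)(C)[C@@H]2CC[C@@]1(C)O | target

Total step count: 8. Longest linear sequence: 6 (steps 1, 2, 3, 4, 7, 8); steps 5 and 6 make the side-chain electrophile.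

Steps most likely to fail

Step 3 (radical alkenylation). The nearly planar tertiary radical could be trapped with poor facial selectivity, or hydride reduction of the acceptor could outrun C–C bond formation. The fallback would set out from 4 and come back at 7:
- Allylic oxidation of the ring olefin (CrO3, 3,5-dimethylpyrazole, CH2Cl2, −20 °C) would give (4S)-3,5,5-trimethyl-4-[2-(2-methyl-1,3-dioxolan-2-yl)ethyl]cyclohex-2-en-1-one F1.
- Copper-mediated conjugate addition of vinylmagnesium bromide (CuBr·SMe2, Me3SiCl, THF, −78 °C), which is known to enter anti to a substituent at C4 of cyclohexenones, would give (3R,4S)-3-ethenyl-3,5,5-trimethyl-4-[2-(2-methyl-1,3-dioxolan-2-yl)ethyl]cyclohexan-1-one F2.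
- Wolff–Kishner reduction (N2H4·H2O, KOH, diethylene glycol, 200 °C) would give 2-{2-[(1S,2R)-2-ethenyl-2,6,6-trimethylcyclohexyl]ethyl}-2-methyl-1,3-dioxolane F3.
- Iodosulfonylation (PhSO2Na, I2) would give 2-{2-[(1S,2S)-2-[1-iodo-2-(phenylsulfonyl)ethyl]-2,6,6-trimethylcyclohexyl]ethyl}-2-methyl-1,3-dioxolane F4, and dehydroiodination with DBU would give 7, which is hydrolysed to 8 as in step 3.

Step 4 (key cyclization). Simple reduction of the ketone, reduction or C–S cleavage of the vinyl sulfone, or closure with the oxygen axial could compete with the wanted ring closure. The fallback would set out from 8 and come back at 10: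
- Kinetic enol silylation (LiN(SiMe3)2, Et3SiCl, THF, −78 °C) would give triethyl({4-[(1S,2S)-2,6,6-trimethyl-2-[(E)-2-(phenylsulfonyl)ethenyl]cyclohexyl]but-1-en-2-yl}oxy)silane F5.
- Hydrogen-atom transfer from an iron hydride to its CH2 terminus (Fe(acac)3, PhSiH3, EtOH, 60 °C) would give a neutral α-silyloxy C8 radical. This would close the same bond by intramolecular Giese addition, with the bulky silyloxy group equatorial, to triethyl{[(1R,2R,4aS,8aS)-2,5,5,8a-tetramethyl-1-[(phenylsulfonyl)methyl]decahydronaphthalen-2-yl]oxy}silane F6.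
- Bu4NF would then release 10.

Step 7 (sulfone alkylation). Acetyl transfer from the electrophile to the alkoxide of the dianion, or poor reactivity of the aggregated, hindered dianion, could erode the coupling. The fallback would set out from 10 and come back at 15:
- Silylation of the tertiary hydroxyl (Me3SiOTf, 2,6-lutidine, CH2Cl2, −78 °C) would give trimethyl{[(1R,2R,4aS,8aS)-2,5,5,8a-tetramethyl-1-[(phenylsulfonyl)methyl]decahydronaphthalen-2-yl]oxy}silane F7.
- Its monoanion (n-BuLi, 1.05 equiv, THF–DMPU, −78 °C) would be alkylated with 13 to (2E)-3-methyl-5-(phenylsulfonyl)-5-[(1R,2R,4aS,8aS)-2,5,5,8a-tetramethyl-2-(trimethylsilyloxy)decahydronaphthalen-1-yl]pent-2-en-1-yl acetate F8.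
- PPTS in MeOH would remove the silyl group and give 15.

Further compounds

F1 | step 3 | (4S)-3,5,5-trimethyl-4-[2-(2-methyl-1,3-dioxolan-2-yl)ethyl]cyclohex-2-en-1-one | CC1(CC[C@@H]2C(C)=CC(=O)CC2(C)C)OCCO1
F2 | step 3 | (3R,4S)-3-ethenyl-3,5,5-trimethyl-4-[2-(2-methyl-1,3-dioxolan-2-yl)ethyl]cyclohexan-1-one | CC1(CC[C@H]2C(C)(C)CC(=O)C[C@]2(C)C=C)OCCO1
F3 | step 3 | 2-{2-[(1S,2R)-2-ethenyl-2,6,6-trimethylcyclohexyl]ethyl}-2-methyl-1,3-dioxolane | CC1(CC[C@H]2C(C)(C)CCC[C@]2(C)C=C)OCCO1
F4 | step 3 | 2-{2-[(1S,2S)-2-[1-iodo-2-(phenylsulfonyl)ethyl]-2,6,6-trimethylcyclohexyl]ethyl}-2-methyl-1,3-dioxolane | CC1(CC[C@H]2C(C)(C)CCC[C@]2(C)C(I)CS(=O)(=O)c3ccccc3)OCCO1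
F5 | step 4 | triethyl({4-[(1S,2S)-2,6,6-trimethyl-2-[(E)-2-(phenylsulfonyl)ethenyl]cyclohexyl]but-1-en-2-yl}oxy)silane | C=C(O[Si](CC)(CC)CC)CC[C@H]1C(C)(C)CCC[C@]1(C)/C=C/S(=O)(=O)c2ccccc2
F6 | step 4 | triethyl{[(1R,2R,4aS,8aS)-2,5,5,8a-tetramethyl-1-[(phenylsulfonyl)methyl]decahydronaphthalen-2-yl]oxy}silane | O=S(=O)(C[C@@H]1[C@@]2(C)CCCC(C)(C)[C@@H]2CC[C@@]1(C)O[Si](CC)(CC)CC)c3ccccc3
F7 | step 7 | trimethyl{[(1R,2R,4aS,8aS)-2,5,5,8a-tetramethyl-1-[(phenylsulfonyl)methyl]decahydronaphthalen-2-yl]oxy}silane | O=S(=O)(C[C@@H]1[C@@]2(C)CCCC(C)(C)[C@@H]2CC[C@@]1(C)O[Si](C)(C)C)c3ccccc3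
F8 | step 7 | (2E)-3-methyl-5-(phenylsulfonyl)-5-[(1R,2R,4aS,8aS)-2,5,5,8a-tetramethyl-2-(trimethylsilyloxy)decahydronaphthalen-1-yl]pent-2-en-1-yl acetate | CC(=O)OC/C=C(\C)CC([C@@H]1[C@@]2(C)CCCC(C)(C)[C@@H]2CC[C@@]1(C)O[Si](C)(C)C)S(=O)(=O)c3ccccc3
A1 | direct plan | (2E,6E,10E)-geranylgeraniol | CC(C)=CCC/C(C)=C/CC/C(C)=C/CC/C(C)=C/CO
A2 | direct plan | labd-13E-ene-8α,15-diol | OC/C=C(\C)CC[C@@H]1[C@@]2(C)CCCC(C)(C)[C@@H]2CC[C@@]1(C)O
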